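## Retrosynthetic overview

1. Ring C is opened at the O1–C2 bond, so the (2S)-flavanone goes back to the open-chain (E)-2',6'-dihydroxychalcone. In the forward direction a site- and face-selective 6-endo oxa-Michael closure makes this C–O bond and sets C2.
2. The chalcone Cα=Cβ bond is cut (Claisen–Schmidt) into the 3-prenylated 2,6-dihydroxy-4-methoxyacetophenone and 3,4,5-trimethoxybenzaldehyde.
3. The aryl–prenyl bond is cut (phenolate C-alkylation) into 2',6'-dihydroxy-4'-methoxyacetophenone and prenyl bromide.
4. Ring order: rings A and B are bought as arenes. Ring C is the only ring made and is closed last, so the stereocentre meets no later reagent. No protecting groups are used.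

Assumptions: compound 1 is taken as an inexpensive catalogue chemical; the catalyst series meant is the one that gives the (2S) product (checked by CD, negative Cotton effect near 290 nm), and both pseudoenantiomers are equally available.

## Route

Step 1
Reactants: 1 2',6'-dihydroxy-4'-methoxyacetophenone; 2 prenyl bromide (1-bromo-3-methylbut-2-ene)
Product: 3 2',6'-dihydroxy-4'-methoxy-3'-prenylacetophenone
Conditions: KOH (1.0 equiv), H2O, 0 °C → rt, 4 h (1 in slight excess, recovered)
Reagents that add atoms: prenyl bromide (2), CC(C)=CCBr
Why: Phenolate C-alkylation (nuclear prenylation): in water the phenolate oxygen is shielded by hydrogen bonding, so the soft allylic bromide is taken by the electron-rich ring carbon, and because C3 and C5 of 1 are equivalent only one mono-C-prenyl product can form.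

Step 2
Reactants: 3 2',6'-dihydroxy-4'-methoxy-3'-prenylacetophenone; 4 3,4,5-trimethoxybenzaldehyde
Product: 7 (E)-2',6'-dihydroxy-4'-methoxy-3'-prenyl-3,4,5-trimethoxychalcone, via trilithium enolate 5 (not isolated), via trilithium aldolate 6 (not isolated)
Conditions: LiN(SiMe3)2 (3.3 equiv), THF, −78 → 0 °C, 1 h; 4 (1.1 equiv), −78 °C → rt, 16 h; cold 1 M HCl, fast extraction, crystallisation from EtOAc/hexane
Reagents that add atoms: 3,4,5-trimethoxybenzaldehyde (4), COc1cc(C=O)cc(OC)c1OC
Why: Claisen–Schmidt aldol condensation: full deprotonation gives a THF-soluble trianion whose enolate carbon adds to the non-enolisable aldehyde, E1cB loss of LiOH on warming gives the conjugated (E)-enone, and the diphenolate form keeps the chain open until the cold quench.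

Step 3
Reactants: 7 (E)-2',6'-dihydroxy-4'-methoxy-3'-prenyl-3,4,5-trimethoxychalcone
Product: 8 artoflavanone = (2S)-5-hydroxy-7-methoxy-6-prenyl-3',4',5'-trimethoxyflavanone
Conditions: N-[3,5-bis(trifluoromethyl)phenyl]thiourea of 9-amino-9-deoxy-epi-quinine or -epi-quinidine (10 mol %; pseudoenantiomer chosen for 8), toluene/CH2Cl2 9:1 (0.05 M), −30 °C, 72 h; cold filtration through SiO2 to remove the amine, chromatography, recrystallisation
Reagents that add atoms: none
Why: Proposed new method: site- and enantioselective 6-endo-trig intramolecular oxa-Michael addition of a free, unsymmetrical 2',6'-dihydroxychalcone under bifunctional Brønsted base/hydrogen-bond-donor catalysis, which forms the O1–C2 bond, closes ring C and sets C2; the 2'-OH, pressed against the carbonyl by the neighbouring prenyl group, stays in its intramolecular hydrogen bond (it polarises the enone and is masked as a nucleophile), the free, less hindered and more acidic 6'-OH is deprotonated by the quinuclidine nitrogen to a contact ion pair while the thiourea N–H bonds hold the carbonyl oxygen, so the phenoxide is delivered to the Si face of C-β (this gives 2S) and the quinuclidinium returns the proton to C-α; because the second ortho-OH makes closure much faster and more exergonic than in mono-hydroxychalcones, the reaction runs at −30 °C with a weak amine, where uncatalysed closure and racemising retro-Michael opening are slow; the closest known reaction types are the cinchona-thiourea-catalysed oxa-Michael cyclisation of 2'-hydroxychalcones activated by an α-ester group and the enzymatic chalcone isomerase closure, neither shown for a substrate with two competing, non-equivalent phenols.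

## Compound list

1 | 2',6'-dihydroxy-4'-methoxyacetophenone, 1-(2,6-dihydroxy-4-methoxyphenyl)ethan-1-one | CC(=O)c1c(O)cc(OC)cc1O | starting material
2 | prenyl bromide, 1-bromo-3-methylbut-2-ene | CC(C)=CCBr | starting material
3 | 1-[2,6-dihydroxy-4-methoxy-3-(3-methylbut-2-en-1-yl)phenyl]ethan-1-one | CC(=O)c1c(O)cc(OC)c(CC=C(C)C)c1O | intermediate
4 | 3,4,5-trimethoxybenzaldehyde | COc1cc(C=O)cc(OC)c1OC | starting material
5 | trilithium salt of 3 (methyl ketone enolate plus both phenolates) | [Li+].[Li+].[Li+].C=C([O-])c1c([O-])cc(OC)c(CC=C(C)C)c1[O-] | intermediate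
6 | trilithium aldolate of 3 and 4 (β-alkoxide plus both phenolates, racemic at the carbinol carbon) | [Li+].[Li+].[Li+].COc1cc([O-])c(C(=O)CC([O-])c2cc(OC)c(OC)c(OC)c2)c([O-])c1CC=C(C)C | intermediate
7 | (E)-1-[2,6-dihydroxy-4-methoxy-3-(3-methylbut-2-en-1-yl)phenyl]-3-(3,4,5-trimethoxyphenyl)prop-2-en-1-one | COc1cc(O)c(C(=O)/C=C/c2cc(OC)c(OC)c(OC)c2)c(O)c1CC=C(C)C | intermediate
8 | artoflavanone, (2S)-5-hydroxy-7-methoxy-6-(3-methylbut-2-en-1-yl)-2-(3,4,5-trimethoxyphenyl)-2,3-dihydro-4H-chromen-4-one | COc1cc2c(c(O)c1CC=C(C)C)C(=O)C[C@@H](c1cc(OC)c(OC)c(OC)c1)O2 | target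

## Step count and risks

Total steps: 3. Longest linear sequence: 3.

**Step 3 (the proposed new step) is the most likely to fail.**
- The ee may be eroded by uncatalysed closure or by retro-Michael opening.
- Part of the material may close through the 2'-OH and give the 8-prenyl regioisomer, which is removable by chromatography.
- The sense of induction has to be established.

The fallback uses known chemistry and replaces asymmetric catalysis by resolution. It sets out from 7. Closure with NaOAc in refluxing EtOH gives, after chromatography, the racemic flavanone F1. Preparative HPLC on an amylose tris(3,5-dimethylphenylcarbamate) phase (hexane/i-PrOH) then separates F1 into 8 and the (2R)-enantiomer F2. F2 is returned to F1 under the same NaOAc conditions through the chalcone equilibrium and resolved again. The fallback comes back to the route at 8.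

**Step 1 is second.** O-alkylation, double prenylation and hydrolysis of 2 may hold the yield near 40 %. The fallback replaces direct C-alkylation by O-alkylation and sigmatropic transfer. It sets out from 1 and 2. K2CO3 in refluxing acetone gives the aryl prenyl ether F3, because the second OH is chelated and stays free. Heating F3 in N,N-diethylaniline at 200 °C starts a tandem Claisen–Cope rearrangement that carries the prenyl group, un-inverted, to the position para to the ether oxygen. By the symmetry of 1 that product is compound 3, where the fallback rejoins the route.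

**Step 2 is third.** The polyanion may react sluggishly, and part of 7 may close to racemic flavanone during the quench. Any such material must be removed before step 3, since it would lower the ee. The fallback changes to a protected substrate. It sets out from 3.
- MOMCl (1.1 equiv) and i-Pr2NEt in CH2Cl2 at 0 °C cap the unhindered 6-OH and give the mono-MOM ether F4.
- Classical KOH/EtOH Claisen–Schmidt condensation of F4 with 4 gives the MOM-protected chalcone F5.
- Brief treatment of F5 with dilute HCl in MeOH at rt releases 7, where the fallback rejoins the route.

## Further compounds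

F1 | step 3 | racemic 5-hydroxy-7-methoxy-6-prenyl-3',4',5'-trimethoxyflavanone | COc1cc2c(c(O)c1CC=C(C)C)C(=O)CC(c1cc(OC)c(OC)c(OC)c1)O2
F2 | step 3 | (2R)-5-hydroxy-7-methoxy-6-prenyl-3',4',5'-trimethoxyflavanone | COc1cc2c(c(O)c1CC=C(C)C)C(=O)C[C@H](c1cc(OC)c(OC)c(OC)c1)O2
F3 | step 1 | 1-[2-hydroxy-4-methoxy-6-(3-methylbut-2-en-1-yloxy)phenyl]ethan-1-one | CC(=O)c1c(O)cc(OC)cc1OCC=C(C)C
F4 | step 2 | 1-[2-hydroxy-4-methoxy-6-(methoxymethoxy)-3-(3-methylbut-2-en-1-yl)phenyl]ethan-1-one | CC(=O)c1c(O)c(CC=C(C)C)c(OC)cc1OCOC
F5 | step 2 | (E)-2'-hydroxy-4'-methoxy-6'-(methoxymethoxy)-3'-prenyl-3,4,5-trimethoxychalcone | COCOc1cc(OC)c(CC=C(C)C)c(O)c1C(=O)/C=C/c1cc(OC)c(OC)c(OC)c1
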